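## Retrosynthetic overview
- The target comes from its 8-allyl / 4a-(E)-crotyl analogue by one double cross-metathesis. The two placeholders leave a single trisubstituted alkene in the molecule at the ring-closing stage.
- Key disconnection O1–C2: the pyran is closed last, by an anodic, selenium-catalysed dehydrogenative cycloetherification of a lupulone-type dienone.
- Disconnection C4a–CH2 (quaternary centre): a suprafacial dearomative aryl Claisen shift of an (R)-but-3-en-2-yl ether. Its stereocentre is bought as (S)-but-3-en-2-ol.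
- The substitution pattern is built on phlorisovalerophenone by C-allylation, para-O-dimethylpropargylation (later the prenyl group, by semihydrogenation and [3,3] shift) and Mitsunobu etherification.
- Ring order: the carbocycle is bought as an arene and dearomatised in step 4. The pyran is formed in step 5.

Assumption: phlorisovalerophenone and (S)-but-3-en-2-ol (same configuration as L-lactic acid) are taken as catalogue compounds, and all β-triketones are drawn in the tautomer of the target SMILES.

## Route

Step 1
Reactants: 1 phlorisovalerophenone; 2 allyl bromide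
Product: 3 1-(3-allyl-2,4,6-trihydroxyphenyl)-3-methylbutan-1-one
Conditions: KOH (1.1 equiv), H2O, 0 °C to rt, 2 (1.0 equiv) added slowly
Reagents that add atoms: allyl bromide, C=CCBr
Why: In water the ambident phloroglucinolate is alkylated at carbon (C-allylation of an acylphloroglucinol, as in the classical hop-acid syntheses), slow addition of one equivalent holds it at the mono stage, and the allyl group blocks this carbon and stands in for the later 8-prenyl group; no stereocentre is formed.

Step 2
Reactants: 3 1-(3-allyl-2,4,6-trihydroxyphenyl)-3-methylbutan-1-one; 4 3-chloro-3-methylbut-1-yne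
Product: 5 1-[3-allyl-2,6-dihydroxy-4-(2-methylbut-3-yn-2-yloxy)phenyl]-3-methylbutan-1-one
Conditions: CuCl2·2H2O (1 mol %), DBU (1.3 equiv), MeCN, 0 °C
Reagents that add atoms: 3-chloro-3-methylbut-1-yne, CC(C)(Cl)C#C
Why: Copper-catalysed propargylic etherification takes the only non-chelated and most acidic OH (para to the acyl group), which masks this oxygen for step 3 and brings in the five carbons of the future pyran.

Step 3
Reactants: 5 1-[3-allyl-2,6-dihydroxy-4-(2-methylbut-3-yn-2-yloxy)phenyl]-3-methylbutan-1-one; 6 (S)-but-3-en-2-ol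
Product: 7 1-[3-allyl-6-[(2R)-but-3-en-2-yloxy]-2-hydroxy-4-(2-methylbut-3-yn-2-yloxy)phenyl]-3-methylbutan-1-one
Conditions: PPh3, DIAD, THF, 0 °C to rt
Reagents that add atoms: (S)-but-3-en-2-ol, C[C@H](O)C=C
Why: Mitsunobu reaction, in which only the ortho OH next to the free ring CH is accessible (the other is flanked by the allyl group and stays chelated) and SN2 displacement inverts the bought (S)-carbinol to the (R)-ether, placing the stereocentre next to the carbon that becomes C4a.

Step 4
Reactants: 7 1-[3-allyl-6-[(2R)-but-3-en-2-yloxy]-2-hydroxy-4-(2-methylbut-3-yn-2-yloxy)phenyl]-3-methylbutan-1-one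
Product: 10 (6R)-4-allyl-6-[(2E)-but-2-enyl]-3,5-dihydroxy-2-(3-methylbutanoyl)-6-(3-methylbut-2-enyl)cyclohexa-2,4-dien-1-one, via dimethylallyl ether 8 (not isolated), via prenyl phenol 9 (not isolated)
Conditions: H2 (1 atm, stopped at 1.0 equiv), Pd/CaCO3 poisoned with Pb(OAc)2, quinoline, EtOAc, rt; filter; o-xylene, BHT, Ar, 80 °C then 140 °C
Reagents that add atoms: none
Why: Semihydrogenation gives the strained ether 8, whose aromatic Claisen rearrangement at 80 °C puts a linear prenyl group on the only free ortho CH (9), and at 140 °C the but-3-en-2-yl ether, now blocked at both ortho positions, shifts by a suprafacial chair [3,3] (dearomative Claisen rearrangement with 1,3-chirality transfer, methyl equatorial, hence E-crotyl) to the prenyl-bearing carbon, trading the (R)-carbinol centre for the (R)-quaternary centre in a stable, enolised lupulone-type triketone.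

Step 5
Reactants: 10 (6R)-4-allyl-6-[(2E)-but-2-enyl]-3,5-dihydroxy-2-(3-methylbutanoyl)-6-(3-methylbut-2-enyl)cyclohexa-2,4-dien-1-one
Product: 12 (4aR)-8-allyl-4a-[(2E)-but-2-enyl]-7-hydroxy-2,2-dimethyl-6-(3-methylbutanoyl)-2H-chromen-5(4aH)-one, via C3 phenylselenide 11 (not isolated)
Conditions: (PhSe)2 (10 mol %), n-Bu4NPF6 (0.1 M), MeCN/HFIP 9:1, graphite anode, Pt cathode, undivided cell, 5 mA, 2.2–2.5 F/mol, Ar, rt
Reagents that add atoms: none
Why: Proposed new method: anodic organoselenium catalysis with the enolic oxygen of a dearomatised acylphloroglucinol as nucleophile; the anode turns (PhSe)2 into a PhSe+ equivalent that binds reversibly to the only trisubstituted (most electron-rich) alkene, the free vinylogous-acid OH next to the quaternary carbon opens the seleniranium ion at its tertiary carbon (Markovnikov, 6-endo) to form O1–C2 and selenide 11, a second anodic oxidation raises 11 to tetravalent selenium, which leaves with a C4 hydrogen (C2 has none) to give C3=C4 and return the catalyst, protons go to H2 at the cathode, and the C4a centre is untouched; the closest known reaction types are selenium-π-acid-catalysed dehydrogenative allylic etherification and lactonisation of simple alkenes (light-driven aerobic or anodic) and the stoichiometric PhSeCl/H2O2 chromene synthesis from o-prenylphenols.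

Step 6
Reactants: 12 (4aR)-8-allyl-4a-[(2E)-but-2-enyl]-7-hydroxy-2,2-dimethyl-6-(3-methylbutanoyl)-2H-chromen-5(4aH)-one; 13 2-methylbut-2-ene
Product: 14 (4aR)-7-hydroxy-2,2-dimethyl-6-(3-methylbutanoyl)-4a,8-bis(3-methylbut-2-enyl)-2H-chromen-5(4aH)-one (target)
Conditions: second-generation Hoveyda–Grubbs catalyst RuCl2(H2IMes)(=CH-C6H4-2-OiPr) (2 × 5 mol %), 13 (large excess)/CH2Cl2, 40 °C
Reagents that add atoms: 2-methylbut-2-ene, CC=C(C)C
Why: Olefin cross-metathesis exchanges the terminal allyl and the E-crotyl alkene for isopropylidene in one operation (the usual allyl-to-prenyl conversion of polyprenylated acylphloroglucinol work), while the cis C3=C4 alkene between two fully substituted carbons is too hindered to react and the stereocentre is not touched.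

## Compound list
1 | phlorisovalerophenone, 3-methyl-1-(2,4,6-trihydroxyphenyl)butan-1-one | CC(C)CC(=O)c1c(O)cc(O)cc1O | starting material
2 | allyl bromide | C=CCBr | starting material
3 | 1-(3-allyl-2,4,6-trihydroxyphenyl)-3-methylbutan-1-one | CC(C)CC(=O)c1c(O)cc(O)c(CC=C)c1O | intermediate
4 | 3-chloro-3-methylbut-1-yne | CC(C)(Cl)C#C | starting material
5 | 1-[3-allyl-2,6-dihydroxy-4-(2-methylbut-3-yn-2-yloxy)phenyl]-3-methylbutan-1-one | CC(C)CC(=O)c1c(O)cc(OC(C)(C)C#C)c(CC=C)c1O | intermediate
6 | (S)-but-3-en-2-ol | C[C@H](O)C=C | starting material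
7 | 1-[3-allyl-6-[(2R)-but-3-en-2-yloxy]-2-hydroxy-4-(2-methylbut-3-yn-2-yloxy)phenyl]-3-methylbutan-1-one | CC(C)CC(=O)c1c(O[C@H](C)C=C)cc(OC(C)(C)C#C)c(CC=C)c1O | intermediate
8 | 1-[3-allyl-6-[(2R)-but-3-en-2-yloxy]-2-hydroxy-4-(2-methylbut-3-en-2-yloxy)phenyl]-3-methylbutan-1-one (dimethylallyl ether) | CC(C)CC(=O)c1c(O[C@H](C)C=C)cc(OC(C)(C)C=C)c(CC=C)c1O | intermediate
9 | 1-[3-allyl-6-[(2R)-but-3-en-2-yloxy]-2,4-dihydroxy-5-(3-methylbut-2-enyl)phenyl]-3-methylbutan-1-one (prenyl phenol) | CC(C)CC(=O)c1c(O[C@H](C)C=C)c(CC=C(C)C)c(O)c(CC=C)c1O | intermediate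
10 | (6R)-4-allyl-6-[(2E)-but-2-enyl]-3,5-dihydroxy-2-(3-methylbutanoyl)-6-(3-methylbut-2-enyl)cyclohexa-2,4-dien-1-one | CC(C)CC(=O)C1=C(O)C(CC=C)=C(O)[C@](CC=C(C)C)(C/C=C/C)C1=O | intermediate
11 | (4aR)-8-allyl-4a-[(2E)-but-2-enyl]-7-hydroxy-2,2-dimethyl-6-(3-methylbutanoyl)-3-(phenylselanyl)-3,4-dihydro-2H-chromen-5(4aH)-one (C3 epimers) | C=CCC1=C2OC(C)(C)C([Se]c3ccccc3)C[C@@]2(C/C=C/C)C(=O)C(C(=O)CC(C)C)=C1O | intermediate
12 | (4aR)-8-allyl-4a-[(2E)-but-2-enyl]-7-hydroxy-2,2-dimethyl-6-(3-methylbutanoyl)-2H-chromen-5(4aH)-one | C=CCC1=C2OC(C)(C)C=C[C@@]2(C/C=C/C)C(=O)C(C(=O)CC(C)C)=C1O | intermediate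
13 | 2-methylbut-2-ene | CC=C(C)C | starting material
14 | (4aR)-7-hydroxy-2,2-dimethyl-6-(3-methylbutanoyl)-4a,8-bis(3-methylbut-2-enyl)-2H-chromen-5(4aH)-one | CC(C)=CCC1=C2OC(C)(C)C=C[C@@]2(CC=C(C)C)C(=O)C(C(=O)CC(C)C)=C1O | target

## Step count and risks
Total steps: 6. Longest linear sequence: 6 (from phlorisovalerophenone).

**Step 3 (Mitsunobu etherification).**
- Risk: the hydroxyl is chelated and sits next to the acyl group, so conversion may be low. SN2' leakage to the achiral crotyl ether, or partial ionisation, would cost enantiopurity.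
- Fallback, from 5 back to 7: SN2 inversion is replaced by a metal-allyl substitution that runs with net retention. (R)-But-3-en-2-ol F1 is acylated with methyl chloroformate and pyridine to (R)-but-3-en-2-yl methyl carbonate F2. The copper phenoxide made from 5 with LiN(SiMe3)2 and CuI is then allylated with F2 under RhCl(PPh3)3/P(OMe)3 in THF at 0 °C to rt. This is the enantiospecific, branched-selective rhodium-catalysed allylic etherification, and it gives 7 directly.

**Step 4 (semihydrogenation and double Claisen cascade).**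
- Risk: the dearomative shift starts from an oxygen flanked by the acyl group. It may leak to the acyl-bearing carbon, go on by a Cope shift to the para carbon, or lose fidelity through boat or Z pathways. The enantiomer ratio of 10 is checked by HPLC on a chiral phase and 10 is recrystallised if needed.
- Fallback, from 5 back to 10: the crotyl group is launched from the para oxygen, which has no acyl neighbour. Compound 5 is semihydrogenated as in step 4 to 1-[3-allyl-2,6-dihydroxy-4-(2-methylbut-3-en-2-yloxy)phenyl]-3-methylbutan-1-one F3. At 80 °C this rearranges to 1-[3-allyl-2,4,6-trihydroxy-5-(3-methylbut-2-enyl)phenyl]-3-methylbutan-1-one F4.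
- Mitsunobu reaction of its most acidic (para) OH with (R)-but-3-en-2-ol F1 gives 1-[3-allyl-4-[(2S)-but-3-en-2-yloxy]-2,6-dihydroxy-5-(3-methylbut-2-enyl)phenyl]-3-methylbutan-1-one F5. The launch side is the mirror image of the one in the main route, so the opposite carbinol configuration is needed. Heating shifts the group to the prenyl-bearing carbon to give the same (R)-10. The isomer from attack at the allyl-bearing carbon is removed by chromatography.

**Step 5 (proposed new anodic cyclisation).**
- Risk: the electron-rich enol may be oxidised at the anode in place of the diselenide, leading to radical carbocyclisation or oxygenation. The acyl-side oxygen may also close the ring.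
- Fallback with known chemistry, from 10 back to 12: a stoichiometric polar halo-etherification followed by dehydrohalogenation, as used to turn o-prenylphenols into 2,2-dimethylchromenes. N-Iodosuccinimide in CH2Cl2 at 0 °C closes the same ring on the trisubstituted alkene to (4aR)-8-allyl-4a-[(2E)-but-2-enyl]-7-hydroxy-3-iodo-2,2-dimethyl-6-(3-methylbutanoyl)-3,4-dihydro-2H-chromen-5(4aH)-one F6. DBU in toluene at 80 °C then removes HI toward C4, the only side that carries hydrogen.

## Further compounds
F1 | step 3 | (R)-but-3-en-2-ol | C[C@@H](O)C=C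
F2 | step 3 | (R)-but-3-en-2-yl methyl carbonate | COC(=O)O[C@H](C)C=C
F3 | step 4 | 1-[3-allyl-2,6-dihydroxy-4-(2-methylbut-3-en-2-yloxy)phenyl]-3-methylbutan-1-one | CC(C)CC(=O)c1c(O)cc(OC(C)(C)C=C)c(CC=C)c1O
F4 | step 4 | 1-[3-allyl-2,4,6-trihydroxy-5-(3-methylbut-2-enyl)phenyl]-3-methylbutan-1-one | CC(C)CC(=O)c1c(O)c(CC=C(C)C)c(O)c(CC=C)c1O
F5 | step 4 | 1-[3-allyl-4-[(2S)-but-3-en-2-yloxy]-2,6-dihydroxy-5-(3-methylbut-2-enyl)phenyl]-3-methylbutan-1-one | CC(C)CC(=O)c1c(O)c(CC=C(C)C)c(O[C@@H](C)C=C)c(CC=C)c1O
F6 | step 5 | (4aR)-8-allyl-4a-[(2E)-but-2-enyl]-7-hydroxy-3-iodo-2,2-dimethyl-6-(3-methylbutanoyl)-3,4-dihydro-2H-chromen-5(4aH)-one (C3 epimers) | C=CCC1=C2OC(C)(C)C(I)C[C@@]2(C/C=C/C)C(=O)C(C(=O)CC(C)C)=C1O
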